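Assumption: the SMILES is taken literally, i.e. a (2S,3R)-trans dihydrobenzofuran with a Z enal; 2-(furan-2-yl)acetic acid, vanillin acetate and ethyl (Z)-3-iodoacrylate are treated as catalogue items.

**Retrosynthetic overview** (ring A = guaiacyl ring, ring B = benzo ring, ring C = dihydrofuran, ring D = 4-hydroxybenzoate ring)
1. Z-enal ⇐ MnO2 oxidation of the Z-allylic alcohol ⇐ Suzuki coupling of a C5 aryl boronate with (Z)-3-iodoallyl alcohol; the benzoate comes from a Mitsunobu reaction with unprotected 4-hydroxybenzoic acid.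
2. C5 boronate ⇐ sterically controlled C–H borylation; C5–H is the only aromatic C–H with no ortho substituent.
3. Rings B and C ⇐ one gold-catalysed furan–ynol ether cycloisomerisation: four furan carbons plus two alkyne carbons become ring B, the O–C–C tether becomes ring C, and the furan oxygen becomes the 7-OH (later 7-OMe).
4. Ynol ether ⇐ secondary alcohol + trichloroethylene; the alcohol ⇐ Evans syn-aldol of a furylacetyl oxazolidinone with vanillin acetate, which sets both stereocentres.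
5. Ring order: rings A and D are bought; rings B and C are formed together in step 6; no ring is formed afterwards.

**Route**

Step 1
Reactants: 1 2-(furan-2-yl)acetic acid; 2 (4S)-4-benzyl-1,3-oxazolidin-2-one
Product: 4 (4S)-4-benzyl-3-[2-(furan-2-yl)acetyl]-1,3-oxazolidin-2-one, via mixed pivalic anhydride 3 (not isolated)
Conditions: t-BuCOCl, Et3N, THF, −20 °C; then LiCl, 2, −20 °C → rt
Reagents that add atoms: pivaloyl chloride, CC(C)(C)C(Cl)=O (its acyl group sits in 3 only)
Why: Mixed-anhydride N-acylation of the oxazolidinone under LiCl/Et3N activation gives the imide without touching the furan, and no stereocentre is formed.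

Step 2
Reactants: 4 (4S)-4-benzyl-3-[2-(furan-2-yl)acetyl]-1,3-oxazolidin-2-one; 5 4-formyl-2-methoxyphenyl acetate (vanillin acetate)
Product: 7 4-[(1S,2R)-3-[(4S)-4-benzyl-2-oxo-1,3-oxazolidin-3-yl]-2-(furan-2-yl)-1-hydroxy-3-oxopropyl]-2-methoxyphenyl acetate (syn aldol adduct), via (Z)-boron enolate 6 (not isolated)
Conditions: Bu2BOTf, i-Pr2NEt, CH2Cl2, −78 → 0 °C; then 5, −78 → 0 °C; pH 7 buffer, MeOH, 30% H2O2, 0 °C
Reagents that add atoms: dibutylboron triflate, CCCCB(CCCC)OS(=O)(=O)C(F)(F)F (its boron sits in 6 only)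
Why: Evans syn-aldol reaction, in which the (Z)-boron enolate reacts through a closed Zimmerman–Traxler chair on the face away from the benzyl group and so sets both stereocentres (the furyl-bearing carbon that becomes C3 and the carbinol carbon that becomes C2) in the syn relationship and absolute sense that map onto the trans-(2S,3R) ring.

Step 3
Reactants: 7 syn aldol adduct
Product: 8 (1S,2R)-2-(furan-2-yl)-1-(4-hydroxy-3-methoxyphenyl)propane-1,3-diol
Conditions: LiBH4 (4 equiv), H2O (1.1 equiv), THF/Et2O, 0 °C → rt; aq. NH4Cl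
Reagents that add atoms: none
Why: Reductive auxiliary cleavage, in which borohydride reduces the exocyclic imide carbonyl to the primary alcohol (auxiliary recovered) and reduces off the aryl acetate in the same pot, without touching either stereocentre.

Step 4
Reactants: 8 (1S,2R)-2-(furan-2-yl)-1-(4-hydroxy-3-methoxyphenyl)propane-1,3-diol
Product: 9 (1S,2R)-2-(furan-2-yl)-1-{3-methoxy-4-[(triisopropylsilyl)oxy]phenyl}-3-[(triisopropylsilyl)oxy]propan-1-ol
Conditions: i-Pr3SiCl (2.2 equiv), imidazole, DMF, 0 °C → rt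
Reagents that add atoms: triisopropylsilyl chloride, CC(C)[Si](Cl)(C(C)C)C(C)C
Why: Chemoselective silylation, in which the bulky silyl chloride caps the phenol and the primary alcohol but not the hindered secondary benzylic alcohol, the one hydroxyl needed free for step 5.

Step 5
Reactants: 9 bis-silyl alcohol; 10 trichloroethylene
Product: 14 {4-[(1S,2R)-1-(ethynyloxy)-2-(furan-2-yl)-3-[(triisopropylsilyl)oxy]propyl]-2-methoxyphenoxy}triisopropylsilane (ynol ether), via dichlorovinyl ether 11 (not isolated), via chloroethynyl ether 12 (not isolated), via lithium alkynyl ether 13 (not isolated)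
Conditions: KH (2.2 equiv), THF, 0 °C; 10, −40 °C → rt; then n-BuLi (2.6 equiv), −78 °C; MeOH, −78 °C; cold work-up, used at once
Reagents that add atoms: n-butyllithium, [Li]CCCC (its lithium sits in 13 only)
Why: Greene ynol ether synthesis, in which the potassium alkoxide adds to dichloroacetylene formed in situ from 10, n-BuLi eliminates HCl and exchanges the remaining chlorine for lithium, and methanol protonates the acetylide, the C–O bond at the stereocentre never being broken so that its configuration is retained.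

Step 6
Reactants: 14 ynol ether
Product: 15 (2S,3R)-2-{3-methoxy-4-[(triisopropylsilyl)oxy]phenyl}-3-{[(triisopropylsilyl)oxy]methyl}-2,3-dihydro-1-benzofuran-7-ol
Conditions: Ph3PAuNTf2 (2 mol %), 4 Å MS, CH2Cl2, 0 °C → rt
Reagents that add atoms: none
Why: Gold-catalysed furan–yne phenol synthesis (Hashmi type), in which the furan attacks the oxygen-bearing carbon of the gold-activated ynol ether (5-exo), opens and recloses around the former alkyne so that its four carbons and the two alkyne carbons become benzene ring B while the O–C–C tether becomes dihydrofuran ring C, the furan oxygen ends on the former terminal alkyne carbon as the 7-OH because the ring oxygen stabilises that mode of ring opening, and both stereocentres from step 2 are only carried through to give the trans ring.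

Step 7
Reactants: 15 dihydrobenzofuran-7-ol
Product: 16 {4-[(2S,3R)-7-methoxy-3-{[(triisopropylsilyl)oxy]methyl}-2,3-dihydro-1-benzofuran-2-yl]-2-methoxyphenoxy}triisopropylsilane
Conditions: MeI, K2CO3, acetone, rt
Reagents that add atoms: iodomethane, CI
Why: Williamson O-methylation of the only free phenol installs the 7-methoxy group.

Step 8
Reactants: 16 7-methoxy dihydrobenzofuran
Product: 17 5-(4,4,5,5-tetramethyl-1,3,2-dioxaborolan-2-yl) derivative of 16 (2S,3R)
Conditions: [Ir(OMe)(cod)]2 (1.5 mol %), 4,4'-di-tert-butyl-2,2'-bipyridine (3 mol %), B2pin2 (1.0 equiv), THF, 70 °C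
Reagents that add atoms: bis(pinacolato)diboron, CC1(C)OB(OC1(C)C)B1OC(C)(C)C(C)(C)O1
Why: Iridium-catalysed aromatic C–H borylation is governed by sterics, and C5–H of ring B is the only aromatic C–H in 16 with no ortho substituent, so the boryl group goes para to the ring oxygen.

Step 9
Reactants: 17 aryl boronate
Product: 18 4-[(2S,3R)-3-(hydroxymethyl)-7-methoxy-5-(4,4,5,5-tetramethyl-1,3,2-dioxaborolan-2-yl)-2,3-dihydro-1-benzofuran-2-yl]-2-methoxyphenol
Conditions: n-Bu4NF/AcOH (1:1, 3 equiv), THF, rt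
Reagents that add atoms: none
Why: Fluoride-induced desilylation, buffered with AcOH so that the aryl boronate and the benzylic aryl ether see no strong base, frees the primary alcohol and the ring A phenol in one operation.

Step 10
Reactants: 18 boronate diol; 19 4-hydroxybenzoic acid
Product: 20 [(2S,3R)-2-(4-hydroxy-3-methoxyphenyl)-7-methoxy-5-(4,4,5,5-tetramethyl-1,3,2-dioxaborolan-2-yl)-2,3-dihydro-1-benzofuran-3-yl]methyl 4-hydroxybenzoate
Conditions: PPh3, DIAD, THF, 0 °C → rt
Reagents that add atoms: none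
Why: Mitsunobu esterification takes the carboxylic acid (far more acidic than either phenol) as the pronucleophile and the primary alcohol as the electrophile, so the ester forms without phenol protection, and the reacting carbon is not a stereocentre.

Step 11
Reactants: 21 ethyl (Z)-3-iodoprop-2-enoate
Product: 22 (Z)-3-iodoprop-2-en-1-ol
Conditions: i-Bu2AlH (2.2 equiv), CH2Cl2, −78 °C; aq. potassium sodium tartrate
Reagents that add atoms: none
Why: Low-temperature hydride reduction of the ester to the allylic alcohol leaves the Z iodoalkene geometry intact.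

Step 12
Reactants: 20 aryl boronate ester; 22 (Z)-3-iodoprop-2-en-1-ol
Product: 23 [(2S,3R)-2-(4-hydroxy-3-methoxyphenyl)-5-[(1Z)-3-hydroxyprop-1-en-1-yl]-7-methoxy-2,3-dihydro-1-benzofuran-3-yl]methyl 4-hydroxybenzoate
Conditions: Pd(dppf)Cl2 (5 mol %), K3PO4 (3 equiv), THF/H2O, 40 °C
Reagents that add atoms: none
Why: Suzuki–Miyaura coupling of an alkenyl iodide proceeds with retention of alkene geometry, so the Z alkene is installed directly, and the mild phosphate base spares the benzoate and tolerates the free phenols.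

Step 13
Reactants: 23 Z-allylic alcohol
Product: 24 [(2S,3R)-2-(4-hydroxy-3-methoxyphenyl)-7-methoxy-5-[(1Z)-3-oxoprop-1-en-1-yl]-2,3-dihydro-1-benzofuran-3-yl]methyl 4-hydroxybenzoate (target)
Conditions: activated MnO2 (15 equiv), CH2Cl2, rt, dark
Reagents that add atoms: none
Why: Allylic oxidation with activated MnO2 is selective for the allylic alcohol under neutral heterogeneous conditions that should neither isomerise the Z enal nor affect the phenols, the ester or the ring stereocentres.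

**Compound list**

1 | 2-(furan-2-yl)acetic acid | OC(=O)Cc1ccco1 | starting material
2 | (4S)-4-benzyl-1,3-oxazolidin-2-one | O=C1N[C@@H](Cc2ccccc2)CO1 | starting material
3 | 2-(furan-2-yl)acetic pivalic anhydride | CC(C)(C)C(=O)OC(=O)Cc1ccco1 | intermediate
4 | (4S)-4-benzyl-3-[2-(furan-2-yl)acetyl]-1,3-oxazolidin-2-one | O=C(Cc1ccco1)N1C(=O)OC[C@@H]1Cc1ccccc1 | intermediate
5 | 4-formyl-2-methoxyphenyl acetate (vanillin acetate) | CC(=O)Oc1ccc(C=O)cc1OC | starting material
6 | (Z)-dibutylboron enolate of 4 | CCCCB(CCCC)O/C(=C\c1ccco1)N1C(=O)OC[C@@H]1Cc1ccccc1 | intermediate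
7 | 4-[(1S,2R)-3-[(4S)-4-benzyl-2-oxo-1,3-oxazolidin-3-yl]-2-(furan-2-yl)-1-hydroxy-3-oxopropyl]-2-methoxyphenyl acetate | O=C(N1C(=O)OC[C@@H]1Cc1ccccc1)[C@@H](c1ccco1)[C@H](O)c1ccc(OC(C)=O)c(OC)c1 | intermediate
8 | (1S,2R)-2-(furan-2-yl)-1-(4-hydroxy-3-methoxyphenyl)propane-1,3-diol | OC[C@@H](c1ccco1)[C@H](O)c1ccc(O)c(OC)c1 | intermediate
9 | (1S,2R)-2-(furan-2-yl)-1-{3-methoxy-4-[(triisopropylsilyl)oxy]phenyl}-3-[(triisopropylsilyl)oxy]propan-1-ol | CC(C)[Si](C(C)C)(C(C)C)OC[C@@H](c1ccco1)[C@H](O)c1ccc(O[Si](C(C)C)(C(C)C)C(C)C)c(OC)c1 | intermediate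
10 | trichloroethylene | ClC=C(Cl)Cl | starting material
11 | (E)-1,2-dichlorovinyl ether of 9 (1S,2R) | Cl/C=C(/Cl)O[C@H](c1ccc(O[Si](C(C)C)(C(C)C)C(C)C)c(OC)c1)[C@@H](CO[Si](C(C)C)(C(C)C)C(C)C)c1ccco1 | intermediate
12 | chloroethynyl ether of 9 (1S,2R) | ClC#CO[C@H](c1ccc(O[Si](C(C)C)(C(C)C)C(C)C)c(OC)c1)[C@@H](CO[Si](C(C)C)(C(C)C)C(C)C)c1ccco1 | intermediate
13 | lithioethynyl ether of 9 (1S,2R) | [Li]C#CO[C@H](c1ccc(O[Si](C(C)C)(C(C)C)C(C)C)c(OC)c1)[C@@H](CO[Si](C(C)C)(C(C)C)C(C)C)c1ccco1 | intermediate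
14 | {4-[(1S,2R)-1-(ethynyloxy)-2-(furan-2-yl)-3-[(triisopropylsilyl)oxy]propyl]-2-methoxyphenoxy}triisopropylsilane | C#CO[C@H](c1ccc(O[Si](C(C)C)(C(C)C)C(C)C)c(OC)c1)[C@@H](CO[Si](C(C)C)(C(C)C)C(C)C)c1ccco1 | intermediate
15 | (2S,3R)-2-{3-methoxy-4-[(triisopropylsilyl)oxy]phenyl}-3-{[(triisopropylsilyl)oxy]methyl}-2,3-dihydro-1-benzofuran-7-ol | COc1cc([C@H]2Oc3c(O)cccc3[C@@H]2CO[Si](C(C)C)(C(C)C)C(C)C)ccc1O[Si](C(C)C)(C(C)C)C(C)C | intermediate
16 | {4-[(2S,3R)-7-methoxy-3-{[(triisopropylsilyl)oxy]methyl}-2,3-dihydro-1-benzofuran-2-yl]-2-methoxyphenoxy}triisopropylsilane | COc1cc([C@H]2Oc3c(OC)cccc3[C@@H]2CO[Si](C(C)C)(C(C)C)C(C)C)ccc1O[Si](C(C)C)(C(C)C)C(C)C | intermediate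
17 | 5-(4,4,5,5-tetramethyl-1,3,2-dioxaborolan-2-yl) derivative of 16 (2S,3R) | COc1cc([C@H]2Oc3c(OC)cc(B4OC(C)(C)C(C)(C)O4)cc3[C@@H]2CO[Si](C(C)C)(C(C)C)C(C)C)ccc1O[Si](C(C)C)(C(C)C)C(C)C | intermediate
18 | 4-[(2S,3R)-3-(hydroxymethyl)-7-methoxy-5-(4,4,5,5-tetramethyl-1,3,2-dioxaborolan-2-yl)-2,3-dihydro-1-benzofuran-2-yl]-2-methoxyphenol | COc1cc([C@H]2Oc3c(OC)cc(B4OC(C)(C)C(C)(C)O4)cc3[C@@H]2CO)ccc1O | intermediate
19 | 4-hydroxybenzoic acid | OC(=O)c1ccc(O)cc1 | starting material
20 | [(2S,3R)-2-(4-hydroxy-3-methoxyphenyl)-7-methoxy-5-(4,4,5,5-tetramethyl-1,3,2-dioxaborolan-2-yl)-2,3-dihydro-1-benzofuran-3-yl]methyl 4-hydroxybenzoate | COc1cc([C@H]2Oc3c(OC)cc(B4OC(C)(C)C(C)(C)O4)cc3[C@@H]2COC(=O)c2ccc(O)cc2)ccc1O | intermediate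
21 | ethyl (Z)-3-iodoprop-2-enoate | CCOC(=O)/C=C\I | starting material
22 | (Z)-3-iodoprop-2-en-1-ol | OC/C=C\I | intermediate
23 | [(2S,3R)-2-(4-hydroxy-3-methoxyphenyl)-5-[(1Z)-3-hydroxyprop-1-en-1-yl]-7-methoxy-2,3-dihydro-1-benzofuran-3-yl]methyl 4-hydroxybenzoate | COc1cc([C@H]2Oc3c(OC)cc(/C=C\CO)cc3[C@@H]2COC(=O)c2ccc(O)cc2)ccc1O | intermediate
24 | [(2S,3R)-2-(4-hydroxy-3-methoxyphenyl)-7-methoxy-5-[(1Z)-3-oxoprop-1-en-1-yl]-2,3-dihydro-1-benzofuran-3-yl]methyl 4-hydroxybenzoate | COc1cc([C@H]2Oc3c(OC)cc(/C=C\C=O)cc3[C@@H]2COC(=O)c2ccc(O)cc2)ccc1O | target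

**Step count and risks**

Total: 13 steps. Longest linear sequence: 12 steps (steps 1–10, 12, 13, from 1 to 24); step 11 is the only off-line step.

Most likely to fail, in order:

Step 6 (gold-catalysed formation of rings B and C). The ynol ether 14 is a secondary benzylic ethynyl ether that can hydrate, undergo [3,3] rearrangement or be attacked by ring A instead of the furan. The fallback gives up the furan-to-benzene construction and closes only ring C on a bought benzene ring; it sets out from 2 and 5 and comes back at 16. Commercial 2-allyl-6-methoxyphenol is acetylated (Ac2O, pyridine) to 2-allyl-6-methoxyphenyl acetate F3. Ozonolysis (O3, CH2Cl2, −78 °C; Me2S) gives 2-(2-acetoxy-3-methoxyphenyl)acetaldehyde F4, and chlorite oxidation (NaClO2, NaH2PO4, 2-methylbut-2-ene) gives 2-(2-acetoxy-3-methoxyphenyl)acetic acid F5. Acylation of 2 as in step 1 gives the imide F6, and the boron aldol with 5 as in step 2 gives the syn adduct F7. LiBH4 as in step 3 removes the auxiliary and both acetates to give the tetraol F8. Catalytic TsOH in CH2Cl2 then ionises the 4-hydroxybenzylic alcohol, and the ortho phenol of ring B traps the cation to give the thermodynamically preferred trans dihydrobenzofuran diol F9, whose C2 configuration is dictated by the aldol-derived C3 centre. Silylation as in step 4 gives 16, and the route continues with step 8.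

Step 5 (ynol ether formation). The potassium alkoxide may shuffle silyl groups, and 14 is thermally fragile. The fallback avoids any alkoxide and starts from 9, coming back at 12. Formylation of 9 (acetic formic anhydride, pyridine, 0 °C) gives the formate F1. Dichloro-olefination of the formyl group (PPh3, CCl4, THF, 60 °C) gives the 2,2-dichlorovinyl ether F2. n-BuLi at −78 °C eliminates HCl from F2 to give 12, which is carried on to 13 and 14 as in step 5.

Step 13 (final oxidation). MnO2 may partly isomerise the Z enal or attack the electron-rich free phenol of ring A. The fallback carries the aldehyde in masked form and needs no late oxidation; it sets out from 20 and comes back at 24. Commercial 3,3-diethoxyprop-1-yne is iodinated (N-iodosuccinimide, AgNO3 cat., acetone) to 3,3-diethoxy-1-iodoprop-1-yne F10. Diimide reduction (KO2CN=NCO2K, AcOH, MeOH) gives (Z)-3,3-diethoxy-1-iodoprop-1-ene F11. Suzuki coupling of F11 with 20 under the step 12 conditions gives the Z-alkenyl diethyl acetal F12. Mild hydrolysis (oxalic acid on wet SiO2, CH2Cl2, rt) releases 24.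

**Further compounds**

F1 | step 5 | formate ester of 9 (1S,2R) | O=CO[C@H](c1ccc(O[Si](C(C)C)(C(C)C)C(C)C)c(OC)c1)[C@@H](CO[Si](C(C)C)(C(C)C)C(C)C)c1ccco1
F2 | step 5 | 2,2-dichlorovinyl ether of 9 (1S,2R) | ClC(Cl)=CO[C@H](c1ccc(O[Si](C(C)C)(C(C)C)C(C)C)c(OC)c1)[C@@H](CO[Si](C(C)C)(C(C)C)C(C)C)c1ccco1
F3 | step 6 | 2-allyl-6-methoxyphenyl acetate | CC(=O)Oc1c(CC=C)cccc1OC
F4 | step 6 | 2-(2-acetoxy-3-methoxyphenyl)acetaldehyde | CC(=O)Oc1c(CC=O)cccc1OC
F5 | step 6 | 2-(2-acetoxy-3-methoxyphenyl)acetic acid | CC(=O)Oc1c(CC(O)=O)cccc1OC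
F6 | step 6 | (4S)-3-[2-(2-acetoxy-3-methoxyphenyl)acetyl]-4-benzyl-1,3-oxazolidin-2-one | CC(=O)Oc1c(CC(=O)N2C(=O)OC[C@@H]2Cc2ccccc2)cccc1OC
F7 | step 6 | (4S)-3-[(2S,3S)-2-(2-acetoxy-3-methoxyphenyl)-3-(4-acetoxy-3-methoxyphenyl)-3-hydroxypropanoyl]-4-benzyl-1,3-oxazolidin-2-one | O=C(N1C(=O)OC[C@@H]1Cc1ccccc1)[C@@H](c1cccc(OC)c1OC(C)=O)[C@H](O)c1ccc(OC(C)=O)c(OC)c1
F8 | step 6 | (1S,2R)-2-(2-hydroxy-3-methoxyphenyl)-1-(4-hydroxy-3-methoxyphenyl)propane-1,3-diol | OC[C@@H](c1cccc(OC)c1O)[C@H](O)c1ccc(O)c(OC)c1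
F9 | step 6 | 4-[(2S,3R)-3-(hydroxymethyl)-7-methoxy-2,3-dihydro-1-benzofuran-2-yl]-2-methoxyphenol | COc1cc([C@H]2Oc3c(OC)cccc3[C@@H]2CO)ccc1O
F10 | step 13 | 3,3-diethoxy-1-iodoprop-1-yne | CCOC(OCC)C#CI
F11 | step 13 | (Z)-3,3-diethoxy-1-iodoprop-1-ene | CCOC(OCC)/C=C\I
F12 | step 13 | [(2S,3R)-5-[(1Z)-3,3-diethoxyprop-1-en-1-yl]-2-(4-hydroxy-3-methoxyphenyl)-7-methoxy-2,3-dihydro-1-benzofuran-3-yl]methyl 4-hydroxybenzoate | COc1cc([C@H]2Oc3c(OC)cc(/C=C\C(OCC)OCC)cc3[C@@H]2COC(=O)c2ccc(O)cc2)ccc1O
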